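Q, the product, came early and then slowed in the three earlier runs: in ochre it read 13.8 % after 1.00 min and 20.3 % after 2.50 min, with 79.1 % of E still there.

all flasks: E 0.40 M
- grey: Z 0.52 M; run made earlier
- ochre: Z 0.45 M; run made earlier
- blue: Z 0.56 M; run made earlier
- theta: Z 0.400 M; time 5.0 min
- alpha: Z 0.600 M; time 5.0 min

| run | time / min | J / % | Q / % | E / % |
|---|---|---|---|---|
| grey | 0.667 | 3.0 | 13.9 | 84.8 |
| grey | 1.33 | 1.4 | 18.6 | 79.6 |
| grey | 2.00 | 2.8 | 18.0 | 77.1 |
| grey | 2.50 | 4.5 | 21.1 | 76.1 |
| ochre | 0.200 | 0.5 | 5.2 | 93.6 |
| ochre | 0.500 | 0.8 | 9.5 | 87.3 |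
| ochre | 1.00 | 2.3 | 13.8 | 83.3 |
| ochre | 2.50 | 2.3 | 20.3 | 79.1 |
| blue | 0.667 | 4.2 | 14.3 | 84.2 |
| blue | 1.33 | 1.9 | 21.1 | 77.8 |
| blue | 2.00 | 4.7 | 21.9 | 76.4 |
| blue | 2.50 | 4.1 | 22.3 | 74.9 |

(readings scatter by 1 percentage point)

1. which of these there is most of at the end, counted by the E in it, theta (J / Q / E)
2. which of these there is most of at the end, counted by the E in it, alpha (J / Q / E)
3. the largest of these amounts at the end, in percent of the E charged, theta
4. the largest of these amounts at the end, in percent of the E charged, alpha

Let f be the fraction of the E charge left, and x the charge of Z over the charge of E. My bench rule was the pseudo-first-order one, which takes Z as staying at its charge: −ln f grows steadily with x and time t. The first ochre reading gave, as a reading with its scatter,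

rate = −ln f / (x t) = 0.294 /min

For ochre at 2.50 min that rule promised f = 43.7 %, but the reading was 79.1 %, higher. So the rule had a border. I took instead the loss per equivalent of Z, s = −ln f / x at the last reading:

grey 0.210, ochre 0.208, blue 0.206, mean s = 0.208

The border, an estimate from these scattered readings, is where the two rules cross:

s / rate = 0.709 min

The asked time is 7.06 times that, so I dropped time and let the charge of Z carry the reckoning, with f = exp(−s x). In a repeat, E is to be watched before that crossing.

theta: f = 81.2 %

alpha: f = 73.2 %

Even in alpha the E gone into other forms came to 26.8 % by this reckoning, less than the E left, and theta keeps more E, so I put E first in both.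

The forecast also named E and E, with 80 % for theta and 72.5 % for alpha, a little below mine. It reckoned from an equilibrium, adding “A fast-dying reagent would fit too”.

The flasks gave E first, at 78.7 % in theta and 72.7 % in alpha, so the forecast was right.

    E + 2 Z → J (k = 0.430 /M²/min)
    2 Z → D (k = 1.60 /M/min)
    E + Z → Q (k = 0.780 /M/min)
    Z → L (k = 0.550 /min)

In theta, Z went to L 2.0 times as fast as to Q at 0.573 min, and 2.2 times as fast at 5.00 min. By then 0.66 % of the Z charge was left, and E stood 2.5 percentage points below my 81.2 %. The neighbour flask with 0.68 M of Z has x = 1.70, for which s gives f = 70.2 %, and it ended with 70.6 % of E.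

The numbers in the tables are simulated from invented constants; the scatter is artificial.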